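**Plan**
- Retrosynthesis: the two O-benzyl groups and the C3 hydroxyl are removed first. Ring C is then cut at its C2=C3 double bond, then the O1–C2 bond (an aryl ester between the ring A phenol and the ring B acid), and last the aryl–CH2 bond of the side chain.
- Enabling feature: in ring C the C2=C3 bond joins C2, which carries O1 and ring B, to C3, which is alpha to the C4 ketone. C2 can therefore come from an aroyl ester carbonyl and C3 from a phenacyl ylide carbon, both held on ring A.
- Forward order: ring A is built from phloroacetophenone by benzylation, methylation, Elbs oxidation and methylation. The chain is joined to ring B by B-alkyl Suzuki coupling. The ring B acid is esterified onto the ring A phenol, and bromination and PPh3 give the ylide.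
- Ring C is the only ring made; it closes in step 14. C3 hydroxylation and hydrogenolysis finish the route.
- Stereochemistry: the single (S) centre comes from methyl (R)-3-hydroxy-2-methylpropanoate. Its ester carbon becomes the chain CH2 that points to the arene, so the descriptor changes but no bond at the centre is ever broken.

Key step: step 14

Remark: the ring A phenacylidene phosphorane is assumed to survive a cold aqueous carbonate work-up and to attack the aroyl ester only on heating, as keto-stabilised ylides normally do towards esters.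

**Route**

Step 1
Reactants: 1 2',4',6'-trihydroxyacetophenone
Product: 2 1-[4-(benzyloxy)-2,6-dihydroxyphenyl]ethanone
Conditions: BnBr (1.0 equiv), K2CO3 (1.0 equiv), DMF, 0 °C to rt
Reagents that add atoms: benzyl bromide, BrCc1ccccc1
Why: Williamson etherification; the 4-hydroxyl is the most acidic and the only one not hydrogen-bonded to the acetyl carbonyl, so one equivalent of halide and base should alkylate it first.

Step 2
Reactants: 2 1-[4-(benzyloxy)-2,6-dihydroxyphenyl]ethanone
Product: 3 1-[4-(benzyloxy)-2-hydroxy-6-methoxyphenyl]ethanone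
Conditions: Me2SO4 (1.05 equiv), K2CO3, acetone, reflux
Reagents that add atoms: dimethyl sulfate, COS(=O)(=O)OC
Why: Williamson mono-methylation of one of two equivalent hydroxyls; the remaining hydroxyl stays chelated to the carbonyl and should resist a second alkylation under these conditions.

Step 3
Reactants: 3 1-[4-(benzyloxy)-2-hydroxy-6-methoxyphenyl]ethanone
Product: 5 1-[4-(benzyloxy)-3,6-dihydroxy-2-methoxyphenyl]ethanone, via potassium aryl sulfate 4 (not isolated)
Conditions: K2S2O8, KOH (aq), pyridine, 15–20 °C; then HCl (aq), 80 °C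
Reagents that add atoms: potassium peroxodisulfate, [K+].[K+].[O-]S(=O)(=O)OOS(=O)(=O)[O-]
Why: Elbs persulfate oxidation; the phenoxide attacks a peroxide oxygen through the free carbon para to the hydroxyl, and warm dilute acid cleaves the resulting aryl sulfate while the benzyl and methyl ethers should survive.

Step 4
Reactants: 5 1-[4-(benzyloxy)-3,6-dihydroxy-2-methoxyphenyl]ethanone
Product: 6 1-[4-(benzyloxy)-6-hydroxy-2,3-dimethoxyphenyl]ethanone
Conditions: Me2SO4 (1.05 equiv), K2CO3, acetone, reflux
Reagents that add atoms: dimethyl sulfate, COS(=O)(=O)OC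
Why: Williamson methylation that distinguishes the new, unchelated 3-hydroxyl from the 6-hydroxyl held by the ketone, as in the classical preparations of 6-hydroxy-2,3,4-trialkoxyacetophenones.

Step 5
Reactants: 7 methyl (R)-3-hydroxy-2-methylpropanoate
Product: 8 methyl (R)-3-(benzyloxy)-2-methylpropanoate
Conditions: benzyl 2,2,2-trichloroacetimidate, TfOH (cat.), CH2Cl2/cyclohexane, 0 °C to rt
Reagents that add atoms: benzyl 2,2,2-trichloroacetimidate, N=C(OCc1ccccc1)C(Cl)(Cl)Cl
Why: acid-catalysed trichloroacetimidate benzylation, which uses no base and so should neither epimerise the alpha centre nor cause beta-elimination.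

Step 6
Reactants: 8 methyl (R)-3-(benzyloxy)-2-methylpropanoate
Product: 9 (S)-3-(benzyloxy)-2-methylpropan-1-ol
Conditions: LiAlH4, THF, 0 °C; then H2O
Reagents that add atoms: none
Why: hydride reduction of the ester to the primary alcohol; the centre is untouched and its descriptor becomes S only because the priorities of the two CH2O arms swap.

Step 7
Reactants: 9 (S)-3-(benzyloxy)-2-methylpropan-1-ol
Product: 10 (R)-3-(benzyloxy)-2-methylpropanal
Conditions: PhI(OAc)2, TEMPO (cat.), CH2Cl2, rt; used at once without chromatography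
Reagents that add atoms: none
Why: TEMPO-catalysed oxidation with PhI(OAc)2, a base-free method that stops at the aldehyde and is routinely used for alpha-branched aldehydes without loss of configuration.

Step 8
Reactants: 10 (R)-3-(benzyloxy)-2-methylpropanal
Product: 11 (S)-4-(benzyloxy)-3-methylbut-1-ene
Conditions: Ph3PCH3Br, n-BuLi, THF, 0 °C; then 10, −78 °C to rt
Reagents that add atoms: methyltriphenylphosphonium bromide, C[P+](c1ccccc1)(c1ccccc1)c1ccccc1.[Br-]
Why: Wittig methylenation with the non-stabilised ylide, which adds at −78 °C faster than it enolises the aldehyde, so the centre should be carried over intact (S by priority change only).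

Step 9
Reactants: 11 (S)-4-(benzyloxy)-3-methylbut-1-ene; 12 methyl 3-bromo-4-methoxybenzoate
Product: 14 methyl 3-[(3S)-4-(benzyloxy)-3-methylbutyl]-4-methoxybenzoate, via alkylborane 13 (not isolated)
Conditions: 9-BBN, THF, 0 °C to rt; then 12, Pd(dppf)Cl2 (5 mol %), K3PO4 (3 M aq), DMF, 50 °C
Reagents that add atoms: none
Why: anti-Markovnikov hydroboration followed by B-alkyl Suzuki–Miyaura coupling (oxidative addition of the aryl bromide to zerovalent palladium, base-assisted transfer of the primary alkyl group, reductive elimination); phosphate at 50 °C should spare the methyl ester.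

Step 10
Reactants: 14 methyl 3-[(3S)-4-(benzyloxy)-3-methylbutyl]-4-methoxybenzoate
Product: 15 3-[(3S)-4-(benzyloxy)-3-methylbutyl]-4-methoxybenzoic acid
Conditions: LiOH, THF/MeOH/H2O, rt; then HCl (1 M)
Reagents that add atoms: lithium hydroxide, [Li+].[OH-]
Why: saponification of the methyl ester; the benzyl ether, the aryl ether and the remote centre are inert to aqueous hydroxide.

Step 11
Reactants: 15 3-[(3S)-4-(benzyloxy)-3-methylbutyl]-4-methoxybenzoic acid; 6 1-[4-(benzyloxy)-6-hydroxy-2,3-dimethoxyphenyl]ethanone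
Product: 17 2-acetyl-5-(benzyloxy)-3,4-dimethoxyphenyl 3-[(3S)-4-(benzyloxy)-3-methylbutyl]-4-methoxybenzoate, via acid chloride 16 (not isolated)
Conditions: (COCl)2, DMF (cat.), CH2Cl2, 0 °C to rt, evaporate; then 6, Et3N, DMAP (cat.), CH2Cl2, 0 °C to rt
Reagents that add atoms: none
Why: acid chloride formation and DMAP-catalysed O-acylation of the chelated phenol; the amine bases are too weak to enolise the acetyl group, so no Baker–Venkataraman shift should occur.

Step 12
Reactants: 17 2-acetyl-5-(benzyloxy)-3,4-dimethoxyphenyl 3-[(3S)-4-(benzyloxy)-3-methylbutyl]-4-methoxybenzoate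
Product: 18 5-(benzyloxy)-2-(bromoacetyl)-3,4-dimethoxyphenyl 3-[(3S)-4-(benzyloxy)-3-methylbutyl]-4-methoxybenzoate
Conditions: CuBr2 (2.1 equiv), EtOAc/CHCl3 (1:1), reflux
Reagents that add atoms: CuBr2, Br[Cu]Br
Why: King–Ostrum alpha-bromination of an aryl methyl ketone with CuBr2, a heterogeneous reagent known to brominate the enolisable side chain in preference to oxygenated aromatic rings.

Step 13
Reactants: 18 5-(benzyloxy)-2-(bromoacetyl)-3,4-dimethoxyphenyl 3-[(3S)-4-(benzyloxy)-3-methylbutyl]-4-methoxybenzoate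
Product: 20 5-(benzyloxy)-3,4-dimethoxy-2-[(triphenylphosphoranylidene)acetyl]phenyl 3-[(3S)-4-(benzyloxy)-3-methylbutyl]-4-methoxybenzoate, via phosphonium bromide 19 (not isolated)
Conditions: PPh3, toluene, rt; then Na2CO3 (aq), CH2Cl2, 0 °C
Reagents that add atoms: triphenylphosphine, P(c1ccccc1)(c1ccccc1)c1ccccc1
Why: SN2 alkylation of PPh3 by the phenacyl bromide, then deprotonation of the CH2 between the phosphonium and the ketone by cold two-phase carbonate, which is too mild to hydrolyse the aryl ester.

Step 14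
Reactants: 20 5-(benzyloxy)-3,4-dimethoxy-2-[(triphenylphosphoranylidene)acetyl]phenyl 3-[(3S)-4-(benzyloxy)-3-methylbutyl]-4-methoxybenzoate
Product: 21 7-(benzyloxy)-2-{3-[(3S)-4-(benzyloxy)-3-methylbutyl]-4-methoxyphenyl}-5,6-dimethoxy-4H-chromen-4-one
Conditions: toluene, reflux, N2
Reagents that add atoms: none
Why: intramolecular Wittig olefination of an ester carbonyl: the ylide carbon (future C3) adds to the aroyl ester carbonyl (future C2), the adduct closes to an oxaphosphetane, and loss of Ph3PO leaves the C2=C3 double bond. The closest known reaction type is the thermal cyclisation of 2-acyloxyphenacylidene phosphoranes to chromones and flavones. Ring C closes in a 6-exo-trig mode, the ester C=O lying outside the forming ring O1–C2–C3–C4–C4a–C8a. No stereocentre is formed, and the side-chain (S) centre is remote and untouched under these neutral conditions. The selectivity needed is olefination over acyl transfer, in which the tetrahedral adduct would expel the ring A phenoxide and give a C-aroyl ylide; a non-polar solvent without base or nucleophile, the strong P=O bond and the aromatic pyranone formed should favour olefination. Both rings and the chain are already in place, so there is no regiochemical choice.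

Step 15
Reactants: 21 7-(benzyloxy)-2-{3-[(3S)-4-(benzyloxy)-3-methylbutyl]-4-methoxyphenyl}-5,6-dimethoxy-4H-chromen-4-one
Product: 24 7-(benzyloxy)-2-{3-[(3S)-4-(benzyloxy)-3-methylbutyl]-4-methoxyphenyl}-3-hydroxy-5,6-dimethoxy-4H-chromen-4-one, via 3-lithioflavone 22 (not isolated), via dimethyl boronate 23 (not isolated)
Conditions: LiN(i-Pr)2, THF, −78 °C; B(OMe)3, −78 to 0 °C; AcOH, H2O2 (30% aq), 0 °C to rt
Reagents that add atoms: hydrogen peroxide, OO
Why: vinylic lithiation of the flavone at C3 (acidified by the C4 carbonyl and held by the C4=O/5-OMe lithium chelate), borylation, and peroxide-induced migration of carbon from boron to oxygen, the known lithiation–borylation–oxidation route from flavones to flavonols.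

Step 16
Reactants: 24 7-(benzyloxy)-2-{3-[(3S)-4-(benzyloxy)-3-methylbutyl]-4-methoxyphenyl}-3-hydroxy-5,6-dimethoxy-4H-chromen-4-one
Product: 25 3,7-dihydroxy-2-{3-[(3S)-4-hydroxy-3-methylbutyl]-4-methoxyphenyl}-5,6-dimethoxy-4H-chromen-4-one
Conditions: H2 (1 atm), Pd/C (10%), EtOAc/MeOH, rt
Reagents that add atoms: none
Why: catalytic hydrogenolysis of the aryl and the alkyl benzyl ether in one operation; the flavonol enone, the methyl ethers and the stereocentre should be stable at 1 atm and room temperature.

**Compound list**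

1 | 2',4',6'-trihydroxyacetophenone | CC(=O)c1c(O)cc(O)cc1O | starting material
2 | 1-[4-(benzyloxy)-2,6-dihydroxyphenyl]ethanone | CC(=O)c1c(O)cc(OCc2ccccc2)cc1O | intermediate
3 | 1-[4-(benzyloxy)-2-hydroxy-6-methoxyphenyl]ethanone | CC(=O)c1c(O)cc(OCc2ccccc2)cc1OC | intermediate
4 | potassium 3-acetyl-6-(benzyloxy)-4-hydroxy-2-methoxyphenyl sulfate | CC(=O)c1c(O)cc(OCc2ccccc2)c(OS(=O)(=O)[O-])c1OC.[K+] | intermediate (not isolated)
5 | 1-[4-(benzyloxy)-3,6-dihydroxy-2-methoxyphenyl]ethanone | CC(=O)c1c(O)cc(OCc2ccccc2)c(O)c1OC | intermediate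
6 | 1-[4-(benzyloxy)-6-hydroxy-2,3-dimethoxyphenyl]ethanone | CC(=O)c1c(O)cc(OCc2ccccc2)c(OC)c1OC | intermediate
7 | methyl (R)-3-hydroxy-2-methylpropanoate | COC(=O)[C@H](C)CO | starting material
8 | methyl (R)-3-(benzyloxy)-2-methylpropanoate | COC(=O)[C@H](C)COCc1ccccc1 | intermediate
9 | (S)-3-(benzyloxy)-2-methylpropan-1-ol | OC[C@H](C)COCc1ccccc1 | intermediate
10 | (R)-3-(benzyloxy)-2-methylpropanal | O=C[C@H](C)COCc1ccccc1 | intermediate
11 | (S)-4-(benzyloxy)-3-methylbut-1-ene | C=C[C@H](C)COCc1ccccc1 | intermediate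
12 | methyl 3-bromo-4-methoxybenzoate | COC(=O)c1ccc(OC)c(Br)c1 | starting material
13 | 9-[(3S)-4-(benzyloxy)-3-methylbutyl]-9-borabicyclo[3.3.1]nonane | B1(CC[C@H](C)COCc2ccccc2)C2CCCC1CCC2 | intermediate (not isolated)
14 | methyl 3-[(3S)-4-(benzyloxy)-3-methylbutyl]-4-methoxybenzoate | COC(=O)c1ccc(OC)c(CC[C@H](C)COCc2ccccc2)c1 | intermediate
15 | 3-[(3S)-4-(benzyloxy)-3-methylbutyl]-4-methoxybenzoic acid | OC(=O)c1ccc(OC)c(CC[C@H](C)COCc2ccccc2)c1 | intermediate
16 | 3-[(3S)-4-(benzyloxy)-3-methylbutyl]-4-methoxybenzoyl chloride | ClC(=O)c1ccc(OC)c(CC[C@H](C)COCc2ccccc2)c1 | intermediate (not isolated)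
17 | 2-acetyl-5-(benzyloxy)-3,4-dimethoxyphenyl 3-[(3S)-4-(benzyloxy)-3-methylbutyl]-4-methoxybenzoate | CC(=O)c1c(OC)c(OC)c(OCc2ccccc2)cc1OC(=O)c1ccc(OC)c(CC[C@H](C)COCc2ccccc2)c1 | intermediate
18 | 5-(benzyloxy)-2-(bromoacetyl)-3,4-dimethoxyphenyl 3-[(3S)-4-(benzyloxy)-3-methylbutyl]-4-methoxybenzoate | BrCC(=O)c1c(OC)c(OC)c(OCc2ccccc2)cc1OC(=O)c1ccc(OC)c(CC[C@H](C)COCc2ccccc2)c1 | intermediate
19 | {2-[4-(benzyloxy)-6-({3-[(3S)-4-(benzyloxy)-3-methylbutyl]-4-methoxybenzoyl}oxy)-2,3-dimethoxyphenyl]-2-oxoethyl}triphenylphosphonium bromide | [Br-].O=C(C[P+](c1ccccc1)(c1ccccc1)c1ccccc1)c1c(OC)c(OC)c(OCc2ccccc2)cc1OC(=O)c1ccc(OC)c(CC[C@H](C)COCc2ccccc2)c1 | intermediate (not isolated)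
20 | 5-(benzyloxy)-3,4-dimethoxy-2-[(triphenylphosphoranylidene)acetyl]phenyl 3-[(3S)-4-(benzyloxy)-3-methylbutyl]-4-methoxybenzoate | O=C(C=P(c1ccccc1)(c1ccccc1)c1ccccc1)c1c(OC)c(OC)c(OCc2ccccc2)cc1OC(=O)c1ccc(OC)c(CC[C@H](C)COCc2ccccc2)c1 | intermediate
21 | 7-(benzyloxy)-2-{3-[(3S)-4-(benzyloxy)-3-methylbutyl]-4-methoxyphenyl}-5,6-dimethoxy-4H-chromen-4-one | COc1ccc(-c2cc(=O)c3c(OC)c(OC)c(OCc4ccccc4)cc3o2)cc1CC[C@H](C)COCc1ccccc1 | intermediate
22 | 7-(benzyloxy)-2-{3-[(3S)-4-(benzyloxy)-3-methylbutyl]-4-methoxyphenyl}-3-lithio-5,6-dimethoxy-4H-chromen-4-one | COc1ccc(-c2oc3cc(OCc4ccccc4)c(OC)c(OC)c3c(=O)c2[Li])cc1CC[C@H](C)COCc1ccccc1 | intermediate (not isolated)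
23 | dimethyl (7-(benzyloxy)-2-{3-[(3S)-4-(benzyloxy)-3-methylbutyl]-4-methoxyphenyl}-5,6-dimethoxy-4-oxo-4H-chromen-3-yl)boronate | COc1ccc(-c2oc3cc(OCc4ccccc4)c(OC)c(OC)c3c(=O)c2B(OC)OC)cc1CC[C@H](C)COCc1ccccc1 | intermediate (not isolated)
24 | 7-(benzyloxy)-2-{3-[(3S)-4-(benzyloxy)-3-methylbutyl]-4-methoxyphenyl}-3-hydroxy-5,6-dimethoxy-4H-chromen-4-one | COc1ccc(-c2oc3cc(OCc4ccccc4)c(OC)c(OC)c3c(=O)c2O)cc1CC[C@H](C)COCc1ccccc1 | intermediate
25 | 3,7-dihydroxy-2-{3-[(3S)-4-hydroxy-3-methylbutyl]-4-methoxyphenyl}-5,6-dimethoxy-4H-chromen-4-one | COc1ccc(-c2oc3cc(O)c(OC)c(OC)c3c(=O)c2O)cc1CC[C@H](C)CO | target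

**Totals and risks**

Total step count: 16.
Longest linear sequence: 12 steps (steps 5 to 16, from 7); the ring A branch (steps 1 to 4) joins at step 11.

Steps most likely to fail:

1. Step 14. The ylide carbon may be acylated instead of olefinating: the tetrahedral adduct can expel the ring A phenoxide faster than it collapses through the oxaphosphetane. The hindered, electron-rich aroyl ester may also not be attacked before the ylide decomposes. The fallback sets out from 17 and gives up the phosphorus route. KOt-Bu in THF should bring about a Baker–Venkataraman O-to-C aroyl shift to 1-[4-(benzyloxy)-6-hydroxy-2,3-dimethoxyphenyl]-3-{3-[(3S)-4-(benzyloxy)-3-methylbutyl]-4-methoxyphenyl}propane-1,3-dione F1. Cyclodehydration of this diketone with catalytic p-TsOH in hot toluene should close ring C by O1–C2 bond formation, and the route is rejoined at 21.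

2. Step 12. Electrophilic bromination may go to the one free position of ring A or to ring B instead of the acetyl group, and the HBr released may start to cleave a benzyl ether. The fallback sets out from 17 and separates enolisation from halogenation. Soft enolisation with TMSOTf and Et3N in CH2Cl2 at 0 °C, conditions too weakly basic for an aroyl shift, should give 5-(benzyloxy)-3,4-dimethoxy-2-{1-[(trimethylsilyl)oxy]ethenyl}phenyl 3-[(3S)-4-(benzyloxy)-3-methylbutyl]-4-methoxybenzoate F2. This enol ether is far more nucleophilic than either arene and should take bromine from NBS in THF at −78 °C, rejoining the route at 18.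

3. Step 15. LDA may deprotonate elsewhere (the ring A C8–H between two oxygens, or a benzylic OCH2), the lithio species may be borylated incompletely, or the pyranone may open during the oxidative work-up. The fallback sets out from 21 and uses electrophilic oxygen instead of a carbanion. Dimethyldioxirane in acetone/CH2Cl2 should epoxidise the C2=C3 bond to the 2,3-epoxide of 21, F3, formed as both cis-fused diastereomers. A trace of p-TsOH should open this epoxide at C2 and tautomerise it to the flavonol, rejoining the route at 24.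

**Further compounds**

F1 | step 14 | 1-[4-(benzyloxy)-6-hydroxy-2,3-dimethoxyphenyl]-3-{3-[(3S)-4-(benzyloxy)-3-methylbutyl]-4-methoxyphenyl}propane-1,3-dione | COc1ccc(C(=O)CC(=O)c2c(O)cc(OCc3ccccc3)c(OC)c2OC)cc1CC[C@H](C)COCc1ccccc1
F2 | step 12 | 5-(benzyloxy)-3,4-dimethoxy-2-{1-[(trimethylsilyl)oxy]ethenyl}phenyl 3-[(3S)-4-(benzyloxy)-3-methylbutyl]-4-methoxybenzoate | C=C(O[Si](C)(C)C)c1c(OC)c(OC)c(OCc2ccccc2)cc1OC(=O)c1ccc(OC)c(CC[C@H](C)COCc2ccccc2)c1
F3 | step 15 | 2,3-epoxide of 21 (7-(benzyloxy)-2-{3-[(3S)-4-(benzyloxy)-3-methylbutyl]-4-methoxyphenyl}-2,3-epoxy-5,6-dimethoxy-2,3-dihydro-4H-chromen-4-one, epoxide carbons unassigned) | COc1ccc(C23Oc4cc(OCc5ccccc5)c(OC)c(OC)c4C(=O)C2O3)cc1CC[C@H](C)COCc1ccccc1
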